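**Retrosynthetic overview** (eudesmane numbering C1–C15 is used for positions)

1. 21 ⇐ 20 by a Schenck ene reaction of singlet oxygen at the 7(11)-en-8-one; 20 ⇐ 17 by 3-O-angeloylation; 17 ⇐ 16 by α-face OsO4 dihydroxylation of the Δ3 olefin, which sets C3 and C4.
2. 16 ⇐ 12: the C7 isopropylidene comes from acetone (13) by aldol addition and dehydration.
3. Key disconnection, 12 ⇐ 10: ring A is closed at C3=C4 by a titanium ketyl (McMurry) coupling of the C3 aldehyde with the C4 methyl ketone, two carbonyl carbons joined with reversed polarity. The olefin, not the pinacol, is the goal, because any addition to the C4 acetyl group should put the C4 oxygen on the β-face (the wrong C4 epimer).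
4. 10 ⇐ 8 ⇐ 7 ⇐ 4 ⇐ 1 + 2: ozonolysis of a diene unmasks both carbonyl groups. The butenyl arm (a latent propanal homoenolate) is added 1,4 to (+)-verbenone and sets quaternary C10; the isopropenyl arm is released by cyclobutane fragmentation with C5 untouched.
5. Ring order: ring B is the six-membered ring already present in verbenone (freed in step 2); ring A is formed second, in step 5.

Assumption: (1R,5R)-(+)-verbenone (1) is bought as such (it is also one allylic oxidation away from (+)-α-pinene).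

**Route**

Step 1
Reactants: 1 (1R,5R)-(+)-verbenone; 2 but-3-en-1-ylmagnesium bromide
Product: 4 (1R,4R,5R)-4-(but-3-en-1-yl)-4,6,6-trimethylbicyclo[3.1.1]heptan-2-one, via trimethylsilyl enol ether 3 (not isolated)
Conditions: CH2=CHCH2CH2MgBr (1.5 equiv), CuBr·SMe2 (10 mol %), TMSCl, THF, −78 → −30 °C; then 1 M HCl
Reagents that add atoms: chlorotrimethylsilane, C[Si](C)(C)Cl (stays only in 3)
Why: Copper-catalysed, TMSCl-accelerated conjugate addition of a Grignard reagent to the β,β-disubstituted enone; the butenyl group is a latent propanal homoenolate (its CH=CH2 becomes the C3 aldehyde in step 4), so C1 and C10, the β-carbons of two carbonyl groups, are joined, and attack anti to the CMe2 bridge sets the quaternary C10 (4R in 4).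

Step 2
Reactants: 4 (1R,4R,5R)-4-(but-3-en-1-yl)-4,6,6-trimethylbicyclo[3.1.1]heptan-2-one
Product: 7 (3R,4S)-3-(but-3-en-1-yl)-3-methyl-4-(prop-1-en-2-yl)cyclohexan-1-one, via iodo silyl enol ether 5 (not isolated), via isopropenyl silyl enol ether 6 (not isolated)
Conditions: TMSI, CH2Cl2, −20 → 0 °C; DBU (3 equiv), 0 → 25 °C; then 1 M HCl
Reagents that add atoms: iodotrimethylsilane, C[Si](C)(C)I (stays only in 5 and 6)
Why: Iodotrimethylsilane-induced fragmentation of the strained α-keto cyclobutane (cleavage of the bond between the α-bridgehead and the CMe2 carbon to a silyl enol ether plus tertiary iodide, a reaction type known for nopinone- and verbanone-type ketones) followed by E2 loss of HI toward a methyl group, the ring methine being shielded by the adjacent quaternary carbon; no stereocentre is touched, so butenyl (on C10) and isopropenyl (on C5) are trans.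

Step 3
Reactants: 7 (3R,4S)-3-(but-3-en-1-yl)-3-methyl-4-(prop-1-en-2-yl)cyclohexan-1-one
Product: 8 (7R,8S)-7-(but-3-en-1-yl)-7-methyl-8-(prop-1-en-2-yl)-1,4-dioxaspiro[4.5]decane
Conditions: HOCH2CH2OH, PPTS (cat.), benzene, reflux (Dean–Stark)
Reagents that add atoms: ethylene glycol, OCCO
Why: Acid-catalysed ketalisation masks the C8 ketone, the one carbonyl group that must stay out of the reductive coupling; no stereocentre is affected.

Step 4
Reactants: 8 (7R,8S)-7-(but-3-en-1-yl)-7-methyl-8-(prop-1-en-2-yl)-1,4-dioxaspiro[4.5]decane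
Product: 10 3-[(7R,8R)-8-acetyl-7-methyl-1,4-dioxaspiro[4.5]decan-7-yl]propanal, via bis-ozonide 9 (not isolated)
Conditions: O3, CH2Cl2, −78 °C; then PPh3, −78 → 25 °C
Reagents that add atoms: ozone, [O-][O+]=O
Why: Ozonolysis with reductive work-up cleaves both the monosubstituted and the 1,1-disubstituted olefin, so the C3 aldehyde and the C4 methyl ketone are unmasked together under neutral conditions that do not epimerise the α-acetyl centre C5.

Step 5 (key step)
Reactants: 10 3-[(7R,8R)-8-acetyl-7-methyl-1,4-dioxaspiro[4.5]decan-7-yl]propanal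
Product: 12 (4aR,8aR)-5,8a-dimethyl-3,4,4a,7,8,8a-hexahydronaphthalen-2(1H)-one, via ketal alkene 11 (not isolated)
Conditions: TiCl3(DME)1.5, Zn–Cu couple, DME, reflux, 10 added over 20 h; filter; then 1 M HCl, THF, 25 °C
Reagents that add atoms: water, O
Why: McMurry reaction, in which the titanium-bound ketyl radical anion of the aldehyde (a carbonyl carbon with reversed polarity) adds to the neighbouring methyl ketone and the titanium pinacolate is deoxygenated, so two normally electrophilic carbonyl carbons are joined as the C3=C4 olefin of a six-membered ring that is trans-fused because C5 and C10 are already fixed; dilute acid then removes the ketal.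

Step 6
Reactants: 12 (4aR,8aR)-5,8a-dimethyl-3,4,4a,7,8,8a-hexahydronaphthalen-2(1H)-one; 13 acetone
Product: 14 (4aR,8aR)-3-(2-hydroxypropan-2-yl)-5,8a-dimethyl-3,4,4a,7,8,8a-hexahydronaphthalen-2(1H)-one (C3 epimers)
Conditions: LiN(i-Pr)2, THF, −78 °C; then 13, −78 °C; AcOH quench
Reagents that add atoms: none
Why: Directed aldol addition, in which LiN(i-Pr)2 deprotonates kinetically at C7 rather than at C9 (neopentylic, next to quaternary C10) and the lithium enolate adds to acetone; the new C7 stereocentre is inconsequential because it is removed in step 7.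

Step 7
Reactants: 14 (4aR,8aR)-3-(2-hydroxypropan-2-yl)-5,8a-dimethyl-3,4,4a,7,8,8a-hexahydronaphthalen-2(1H)-one
Product: 16 (4aR,8aR)-5,8a-dimethyl-3-(propan-2-ylidene)-3,4,4a,7,8,8a-hexahydronaphthalen-2(1H)-one, via mesylate 15 (not isolated)
Conditions: MsCl, Et3N, CH2Cl2, 0 → 25 °C; then DBU (cat.), 25 °C
Reagents that add atoms: methanesulfonyl chloride, CS(=O)(=O)Cl (stays only in 15)
Why: Mesylation of the tertiary aldol and E1cB elimination, with DBU moving any β,γ-unsaturated (isopropenyl) isomer into conjugation, give the tetrasubstituted isopropylidene enone; no stereocentre is involved.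

Step 8
Reactants: 16 (4aR,8aR)-5,8a-dimethyl-3-(propan-2-ylidene)-3,4,4a,7,8,8a-hexahydronaphthalen-2(1H)-one
Product: 17 (4aR,5S,6R,8aR)-5,6-dihydroxy-5,8a-dimethyl-3-(propan-2-ylidene)-3,4,4a,5,6,7,8,8a-octahydronaphthalen-2(1H)-one (3α,4α-dihydroxy-5αH-eudesm-7(11)-en-8-one)
Conditions: OsO4 (2 mol %), NMO, acetone–H2O (8:1), 0 → 25 °C
Reagents that add atoms: osmium tetroxide, O=[Os](=O)(=O)=O; N-methylmorpholine N-oxide, C[N+]1([O-])CCOCC1; water, O
Why: Upjohn dihydroxylation, in which the electron-rich trisubstituted Δ3 olefin reacts in preference to the tetrasubstituted enone olefin and osmylation from the α-face, anti to the axial C10 methyl, sets C3 (R) and C4 (S) as the cis-3α,4α-diol.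

Step 9
Reactants: 17 3α,4α-dihydroxy-5αH-eudesm-7(11)-en-8-one; 18 angelic acid ((2Z)-2-methylbut-2-enoic acid)
Product: 20 (1S,2R,4aR,8aR)-1-hydroxy-1,4a-dimethyl-6-oxo-7-(propan-2-ylidene)decahydronaphthalen-2-yl (2Z)-2-methylbut-2-enoate (3α-angeloyloxy-4α-hydroxy-5αH-eudesm-7(11)-en-8-one), via mixed anhydride 19 (not isolated)
Conditions: 18, 2,4,6-Cl3C6H2COCl, Et3N, toluene, 25 °C; then 17, toluene, 80 °C
Reagents that add atoms: 2,4,6-trichlorobenzoyl chloride, O=C(Cl)c1c(Cl)cc(Cl)cc1Cl (stays only in 19)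
Why: Yamaguchi esterification through the 2,4,6-trichlorobenzoyl mixed anhydride without DMAP acylates only the secondary C3 hydroxyl (the tertiary C4 hydroxyl is inert) and is the usual way to keep the Z (angelate) geometry from isomerising to the tiglate.

Step 10
Reactants: 20 3α-angeloyloxy-4α-hydroxy-5αH-eudesm-7(11)-en-8-one
Product: 21 (1S,2R,4aR,8aR)-7-(2-hydroperoxypropan-2-yl)-1-hydroxy-1,4a-dimethyl-6-oxo-1,2,3,4,4a,5,6,8a-octahydronaphthalen-2-yl (2Z)-2-methylbut-2-enoate (target)
Conditions: O2, visible light, tetraphenylporphyrin (cat.), CH2Cl2, −20 °C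
Reagents that add atoms: dioxygen, O=O
Why: Schenck ene reaction of singlet oxygen with the s-cis enone, in which oxygen bonds to C11 and the allylic hydrogen is taken from C6 (the CH2 geminal to the carbonyl on the α-carbon, the gem selectivity of α,β-unsaturated carbonyl compounds), moving the double bond to C6=C7 and giving the tertiary hydroperoxide; the conjugated angelate reacts far more slowly and no stereocentre is created.

**Compound list**

1 | (1R,5R)-(+)-verbenone, (1R,5R)-4,6,6-trimethylbicyclo[3.1.1]hept-3-en-2-one | CC1=CC(=O)[C@@H]2C[C@H]1C2(C)C | starting material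
2 | but-3-en-1-ylmagnesium bromide | C=CCC[Mg]Br | starting material
3 | trimethylsilyl enol ether of 4: 4-(but-3-en-1-yl)-4,6,6-trimethyl-2-(trimethylsilyloxy)bicyclo[3.1.1]hept-2-ene, stereocentres as in 4 | C=CCC[C@]1(C)C=C(O[Si](C)(C)C)[C@@H]2C[C@H]1C2(C)C | intermediate
4 | (1R,4R,5R)-4-(but-3-en-1-yl)-4,6,6-trimethylbicyclo[3.1.1]heptan-2-one (butenyl anti to the CMe2 bridge) | C=CCC[C@]1(C)CC(=O)[C@@H]2C[C@H]1C2(C)C | intermediate
5 | (4R,5R)-5-(but-3-en-1-yl)-4-(2-iodopropan-2-yl)-5-methyl-1-(trimethylsilyloxy)cyclohex-1-ene | C=CCC[C@]1(C)CC(O[Si](C)(C)C)=CC[C@H]1C(C)(C)I | intermediate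
6 | (4S,5R)-5-(but-3-en-1-yl)-5-methyl-4-(prop-1-en-2-yl)-1-(trimethylsilyloxy)cyclohex-1-ene | C=CCC[C@]1(C)CC(O[Si](C)(C)C)=CC[C@H]1C(C)=C | intermediate
7 | (3R,4S)-3-(but-3-en-1-yl)-3-methyl-4-(prop-1-en-2-yl)cyclohexan-1-one (butenyl and isopropenyl trans) | C=CCC[C@]1(C)CC(=O)CC[C@H]1C(C)=C | intermediate
8 | (7R,8S)-7-(but-3-en-1-yl)-7-methyl-8-(prop-1-en-2-yl)-1,4-dioxaspiro[4.5]decane | C=CCC[C@]1(C)CC2(OCCO2)CC[C@H]1C(C)=C | intermediate
9 | bis-ozonide of 8 (both C=C converted into 1,2,4-trioxolanes; ring stereocentres as in 8, trioxolane carbons unassigned) | C1(OOCO1)CC[C@]2(C)CC3(OCCO3)CC[C@H]2C4(C)OOCO4 | intermediate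
10 | 3-[(7R,8R)-8-acetyl-7-methyl-1,4-dioxaspiro[4.5]decan-7-yl]propanal | O=CCC[C@]1(C)CC2(OCCO2)CC[C@H]1C(C)=O | intermediate
11 | ethylene ketal of 12: (4a'R,8a'R)-5',8a'-dimethyl-3',4',4a',7',8',8a'-hexahydro-1'H-spiro[1,3-dioxolane-2,2'-naphthalene] | CC1=CCC[C@]2(C)CC3(OCCO3)CC[C@@H]12 | intermediate
12 | (4aR,8aR)-5,8a-dimethyl-3,4,4a,7,8,8a-hexahydronaphthalen-2(1H)-one (trans-fused; 11,12,13-trinor-5αH-eudesm-3-en-8-one) | CC1=CCC[C@]2(C)CC(=O)CC[C@@H]12 | intermediate
13 | acetone | CC(C)=O | starting material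
14 | (4aR,8aR)-3-(2-hydroxypropan-2-yl)-5,8a-dimethyl-3,4,4a,7,8,8a-hexahydronaphthalen-2(1H)-one (C3 epimers) | CC1=CCC[C@]2(C)CC(=O)C(C(C)(C)O)C[C@@H]12 | intermediate
15 | methanesulfonate of 14 (tertiary mesylate) | CC1=CCC[C@]2(C)CC(=O)C(C(C)(C)OS(C)(=O)=O)C[C@@H]12 | intermediate
16 | (4aR,8aR)-5,8a-dimethyl-3-(propan-2-ylidene)-3,4,4a,7,8,8a-hexahydronaphthalen-2(1H)-one (5αH-eudesma-3,7(11)-dien-8-one) | CC1=CCC[C@]2(C)CC(=O)C(=C(C)C)C[C@@H]12 | intermediate
17 | (4aR,5S,6R,8aR)-5,6-dihydroxy-5,8a-dimethyl-3-(propan-2-ylidene)-3,4,4a,5,6,7,8,8a-octahydronaphthalen-2(1H)-one (3α,4α-dihydroxy-5αH-eudesm-7(11)-en-8-one) | O[C@@H]1CC[C@]2(C)CC(=O)C(=C(C)C)C[C@H]2[C@]1(C)O | intermediate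
18 | angelic acid, (2Z)-2-methylbut-2-enoic acid | C/C=C(/C)C(=O)O | starting material
19 | (2Z)-2-methylbut-2-enoic 2,4,6-trichlorobenzoic anhydride | C/C=C(/C)C(=O)OC(=O)c1c(Cl)cc(Cl)cc1Cl | intermediate
20 | (1S,2R,4aR,8aR)-1-hydroxy-1,4a-dimethyl-6-oxo-7-(propan-2-ylidene)decahydronaphthalen-2-yl (2Z)-2-methylbut-2-enoate (3α-angeloyloxy-4α-hydroxy-5αH-eudesm-7(11)-en-8-one) | C/C=C(/C)C(=O)O[C@@H]1CC[C@]2(C)CC(=O)C(=C(C)C)C[C@H]2[C@]1(C)O | intermediate
21 | (1S,2R,4aR,8aR)-7-(2-hydroperoxypropan-2-yl)-1-hydroxy-1,4a-dimethyl-6-oxo-1,2,3,4,4a,5,6,8a-octahydronaphthalen-2-yl (2Z)-2-methylbut-2-enoate (3α-angeloyloxy-11-hydroperoxy-4α-hydroxy-5αH-eudesm-6-en-8-one) | C/C=C(/C)C(=O)O[C@@H]1CC[C@]2(C)CC(=O)C(C(C)(C)OO)=C[C@H]2[C@]1(C)O | target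

**Step count and risks**

Total step count: 10. Longest linear sequence: 10 steps (1 → 21); the route is fully linear.

The three steps most likely to fail:

Step 2 (cyclobutane fragmentation and elimination). The risks are HI addition to the terminal olefin and some elimination toward the ring methine (isopropylidene isomer). The fallback sets out from 4: acetolytic ring opening (BF3·OEt2, Zn(OAc)2, Ac2O, 25 °C) gives the ring-opened enol acetate/tertiary acetate F1. Flash vacuum pyrolysis at about 450 °C removes acetic acid by syn-elimination toward a methyl group to give the isopropenyl enol acetate F2. K2CO3 in MeOH then cleaves the enol acetate and the sequence comes back to the route at 7.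

Step 5 (McMurry ring closure). The risks are loss of the ketal on the Lewis-acidic titanium surface, epimerisation at the α-acetyl centre C5 before coupling, and stalling at the pinacolate. The fallback sets out from 10: SmI2 (THF, t-BuOH, −78 °C) carries out the same ketyl coupling but stops at the cis-3,4-diol F3, whose C3/C4 configuration does not matter. Thiocarbonyldiimidazole (toluene, 80 °C) converts it into the cyclic thionocarbonate F4, and P(OMe)3 at 110 °C (Corey–Winter olefination) extrudes it to the olefin. The sequence comes back to the route at 11, which is hydrolysed to 12 as in step 5.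

Step 9 (angeloylation). The C3 hydroxyl is axial and flanked by a tertiary carbinol, and the angelate can isomerise to the tiglate. The fallback sets out from 17: DCC/DMAP esterification with 2-[bis(2,2,2-trifluoroethoxy)phosphoryl]propanoic acid gives the phosphonate ester F5. KN(SiMe3)2 with 18-crown-6 in THF at −78 °C followed by acetaldehyde (Still–Gennari olefination) builds the Z-trisubstituted double bond on the substrate, and the sequence comes back to the route at 20.

Further compounds
F1 | step 2 | (4R,5R)-4-[2-(acetyloxy)propan-2-yl]-5-(but-3-en-1-yl)-5-methylcyclohex-1-en-1-yl acetate | C=CCC[C@]1(C)CC(OC(C)=O)=CC[C@H]1C(C)(C)OC(C)=O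
F2 | step 2 | (4S,5R)-5-(but-3-en-1-yl)-5-methyl-4-(prop-1-en-2-yl)cyclohex-1-en-1-yl acetate | C=CCC[C@]1(C)CC(OC(C)=O)=CC[C@H]1C(C)=C
F3 | step 5 | cis-3,4-diol ketal: (4a'R,8a'R)-5',8a'-dimethyloctahydro-1'H-spiro[1,3-dioxolane-2,2'-naphthalene]-5',6'-diol (diol carbons unassigned) | OC1CC[C@]2(C)CC3(OCCO3)CC[C@H]2C1(C)O
F4 | step 5 | cyclic thionocarbonate of F3 | S=C1OC2CC[C@]3(C)CC4(OCCO4)CC[C@H]3C2(C)O1
F5 | step 9 | 3-O-{2-[bis(2,2,2-trifluoroethoxy)phosphoryl]propanoyl} ester of 17 | CC(C(=O)O[C@@H]1CC[C@]2(C)CC(=O)C(=C(C)C)C[C@H]2[C@]1(C)O)P(=O)(OCC(F)(F)F)OCC(F)(F)F
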